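Assumption: the target is taken as the constitution given by the SMILES string, drawn in one of its rapidly interconverting enol tautomers; it has no stereocenter and no double-bond geometry to set.

## The problem

- The target (C69H80O24) is a linear chain of six rings joined by five CH2 groups. The end rings A and A′ are 2-butanoyl-3,5-dihydroxy-4,4-dimethylcyclohexa-2,5-dienones (butyrylfilicinic acid units). The inner rings B, C, C′ and B′ are fully substituted butyrylphloroglucinol rings.
- All five bridges are the same kind of bond: a CH2 between two electron-rich rings, made by adding a ring carbon to a quinone-methide-type electrophile. The inner-ring monomer has two equivalent open carbons and the end-ring monomer has one. An undirected condensation therefore behaves as a step-growth polymerization with random termination and gives homologues A–(B)n–A′ that differ by one ring.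
- The bridges are reversible. In alkali or on heating a bridge can fragment by the reverse path (quinone methide plus enolate) and recombine to scrambled chains. This is easiest next to rings A and A′, whose β-triketone enolate is a good leaving group.
- Sixteen acidic OH groups and six chelated aryl or enol ketones rule out protecting-group tactics of reasonable length, and also late strong bases with alkylating agents, strong Lewis acids and oxidants. The quaternary C(CH3)2 carbons must be made at the monomer stage.
- The feature that makes the key step possible: the CH2 carbon between rings C and C′ lies on a mirror plane and divides the molecule into two identical three-ring chains A–B–C. In such a half, ring A is sealed by its quaternary C(CH3)2 carbon and rings A and B carry no ring C–H. Ring C has exactly one unsubstituted sp2 carbon, the C–H between two C–OH carbons and meta to the butyryl-bearing carbon.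
- Each half is therefore a nucleophile with a single reactive carbon. Joining two halves through one carbon atom cannot give anything longer than six rings, because the product has no open ring carbon left.

## Retrosynthesis

**11 to two molecules of 8.** The two C–C bonds of the central CH2 (ring C to CH2 to ring C′) are cut. This is the only bridge whose cleavage gives two identical fragments, so one chain is made once and used twice; any other cut gives two unequal chains. The precursor 8 (C34H40O12) has half the rings and a single nucleophilic ring carbon. The forward reaction must deliver one carbon at the aldehyde oxidation level to that carbon of two molecules of 8 and must leave the four existing bridges untouched.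

**8 to 5 and 6.** The bridge between ring A and ring B is cut. This gives an electrophile with one defined site (5) and a symmetrical two-ring nucleophile (6) whose two open carbons are equivalent, so no regiochemical question arises. Cutting the B–C bridge instead would need an unsymmetrical two-ring piece and one more step. The forward reaction must add one ring C–H carbon of 6 to the exocyclic methylene of 7, the enetrione released from 5, and must do so only once per molecule of 6.

**6 to two molecules of 3.** The CH2 between the two rings is cut. The piece is symmetrical and arises from the monomer and one carbon atom. The forward condensation must stop at two rings.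

**5 to 4.** The C–CH2N bond at C-6 of the filicinic ring is cut. C-6 is the only unsubstituted sp2 carbon of 4, so aminomethylation can occur only there.

**4 to 3.** The two C–CH3 bonds at the quaternary carbon are cut. Ring A is thus derived from the same monomer as rings B and C by a dearomatizing double C-methylation at one open ring carbon, so all six rings of 11 come from 3.

**3 to 1 and 2.** The aryl–acyl bond is cut; mono-acylation of the symmetrical triol 1 by 2 is asked of the forward step.

## Roads not taken

**Alternative 1:** All five bridges are cut at once. The forward step is a one-flask co-condensation of 4 (2 parts), 3 (4 parts) and formaldehyde (5 parts) in dilute alkali. Because 4 terminates chains at random, the six-ring compound would be one member of a distribution that starts with the two-ring compound A1 (A–CH2–A′) and the three-ring compound A2 (A–CH2–B–CH2–A′) and continues upward, together with uncapped chains. No mechanistic handle favors four inner rings, and the homologues share polarity and acidity. The chosen plan fixes the number of inner rings by construction: two per half in step 5, and a final step that cannot change it.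

**Alternative 2:** The bridge between ring B′ and ring A′ is cut last, after growing the chain one ring at a time from one end to the five-ring chain A3 (A–B–C–C′–B′ with one open carbon), which 5 would cap. This needs four successive rounds of aminomethylation and coupling with excess 3 before the capping. Each round is run on a larger intermediate that already holds the labile bridge next to ring A, and the route makes the same bonds twice. The chosen plan uses the mirror plane, reaches the target in six steps and exposes the labile bridge to only one later coupling.

**Alternative 3:** The six ring-to-acyl bonds are cut. The forward key step is a six-fold Friedel–Crafts butyrylation (2, AlCl3) of the acyl-free six-ring skeleton A4, in which every ring has exactly one open carbon, so the regiochemistry would be automatic. Without acyl groups the rings of A4 are as nucleophilic as phloroglucinol itself. Their CH2 bridges are cleaved by Lewis and Brønsted acids through ipso protonation and loss of a benzyl cation, and A4 would have to be assembled with the same chain-length problem but without the moderating acyl groups. Sixteen OH groups would also compete for 2. The chosen plan installs the acyl group first, on the monomer, where it tempers the ring and does no harm later.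

Key step: step 6

## Steps

Step 1
Reactants: 1 phloroglucinol (benzene-1,3,5-triol); 2 butanoyl chloride
Product: 3 1-(2,4,6-trihydroxyphenyl)butan-1-one (butyrylphloroglucinol)
Conditions: AlCl3 (3.5 equiv), CH2Cl2/MeNO2, 0 → 40 °C; then ice/1 M HCl
Reagents that add atoms: none
Why: Friedel–Crafts C-acylation of the very electron-rich triol; the first acyl group, chelated by its ortho OH, deactivates the ring, so the reaction should stop at mono-acylation.

Step 2
Reactants: 3 butyrylphloroglucinol
Product: 4 2-butanoyl-3,5-dihydroxy-4,4-dimethylcyclohexa-2,5-dien-1-one (butyrylfilicinic acid)
Conditions: NaOMe (3.0 equiv), MeI (2.2 equiv), MeOH, 0 → 23 °C; then 1 M HCl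
Reagents that add atoms: iodomethane, CI
Why: Base-mediated dearomatizing C-methylation of an acylphloroglucinol, the classical entry to acylfilicinic acids; the phenolate is alkylated on carbon in MeOH, and the ring carbon that has taken one methyl is the most electron-rich and takes the second, giving the quaternary carbon and a stabilized β-triketone anion that reacts more slowly.

Step 3
Reactants: 4 butyrylfilicinic acid
Product: 5 2-butanoyl-6-[(dimethylamino)methyl]-3,5-dihydroxy-4,4-dimethylcyclohexa-2,5-dien-1-one (Mannich base, an ammonium enolate zwitterion)
Conditions: Me2NCH2NMe2 (1.05 equiv), CH2Cl2, 0 → 23 °C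
Reagents that add atoms: bis(dimethylamino)methane, CN(C)CN(C)C
Why: Mannich aminomethylation; the acidic enol of 4 protonates the aminal to CH2=NMe2+, which is attacked by C-6, the only unsubstituted sp2 ring carbon; 5 should be kept cold and used soon.

Step 4
Reactants: 3 butyrylphloroglucinol (two molecules)
Product: 6 1,1'-[methylenebis(2,4,6-trihydroxybenzene-3,1-diyl)]dibutan-1-one (methylenebis(butyrylphloroglucinol))
Conditions: 37% aq. CH2O (0.25 equiv relative to 3), 1% aq. KOH (1.0 equiv), 0 → 23 °C, 20 min; then 2 M HCl; excess 3 recovered
Reagents that add atoms: formaldehyde, C=O
Why: Classical alkaline formaldehyde condensation of an acylphloroglucinol (hydroxymethylation, quinone methide, addition of a second phenolate); the excess of 3 should hold the chain at two rings because the open carbons of 6 compete with a large pool of monomer.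

Step 5
Reactants: 5 Mannich base of butyrylfilicinic acid; 6 methylenebis(butyrylphloroglucinol) (3 equiv)
Product: 8 2-butanoyl-6-{[3-butanoyl-5-(3-butanoyl-2,4,6-trihydroxybenzyl)-2,4,6-trihydroxyphenyl]methyl}-3,5-dihydroxy-4,4-dimethylcyclohexa-2,5-dien-1-one (three-ring chain A–B–C), via methylidene enetrione 7 (not isolated)
Conditions: AcOH (2 equiv), 1,4-dioxane, 40 °C, argon; excess 6 recovered
Reagents that add atoms: none
Why: Loss of HNMe2 from the zwitterion 5 costs no aromaticity and gives the exocyclic enetrione 7, a strong Michael acceptor; a ring C–H carbon of 6 adds (Mannich-base alkylation of a phenol, as used for unsymmetrical methylene-bridged acylphloroglucinols) and tautomerization restores the aromatic ring; the two open carbons of 6 are equivalent, so only the extent of capping needs control, which the excess of 6 provides.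

Step 6
Reactants: 8 three-ring chain A–B–C (two molecules)
Product: 11 CNP0237140.0 (six-ring chain A–B–C–CH2–C′–B′–A′), via Mannich base 9 (not isolated), via ortho-quinone methide 10 (not isolated)
Conditions: Me2NCH2NMe2 (0.50 equiv), AcOH (2 equiv), 1,4-dioxane, 23 °C, then 70 °C, argon
Reagents that add atoms: bis(dimethylamino)methane, CN(C)CN(C)C
Why: Mannich aminomethylation, ortho-quinone methide formation and conjugate addition of a second phenol carbon, the standard way of bridging two acylphloroglucinol rings with a CH2. The aminal is protonated by the acidic enols of 8 or by AcOH to CH2=NMe2+, which can attack only the one unsubstituted sp2 carbon of ring C, so 0.5 equiv should turn half of 8 into 9. On warming, the ammonium phenolate of 9 loses HNMe2 to give 10, and the untouched half of 8 adds through the same ring C carbon; tautomerization restores both aromatic rings and leaves the central CH2. The closest known reaction type is the coupling of an acylphloroglucinol Mannich base with a second acylphloroglucinol or acylfilicinic acid to a methylene-bridged dimer. No ring is closed and no stereocenter is formed, since the new carbon is a CH2 on the mirror plane. The step needs site selectivity, which is secured because 8 has a single ring C–H and ring A is sealed by C(CH3)2. It needs chain-length fidelity, which is secured because 11 has no open ring carbon, so growth stops at six rings. It also needs the four existing bridges to survive, which the buffered, non-alkaline medium and moderate temperature should favor by slowing the retro-Michael cleavage that scrambles such bridges.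

## Compound list

1 | phloroglucinol (benzene-1,3,5-triol) | Oc1cc(O)cc(O)c1 | starting material
2 | butanoyl chloride | CCCC(=O)Cl | starting material
3 | 1-(2,4,6-trihydroxyphenyl)butan-1-one (butyrylphloroglucinol) | CCCC(=O)c1c(O)cc(O)cc1O | intermediate
4 | 2-butanoyl-3,5-dihydroxy-4,4-dimethylcyclohexa-2,5-dien-1-one (butyrylfilicinic acid) | CCCC(=O)C1=C(O)C(C)(C)C(O)=CC1=O | intermediate
5 | 2-butanoyl-6-[(dimethylamino)methyl]-3,5-dihydroxy-4,4-dimethylcyclohexa-2,5-dien-1-one | CCCC(=O)C1=C(O)C(C)(C)C(O)=C(CN(C)C)C1=O | intermediate
6 | 1,1'-[methylenebis(2,4,6-trihydroxybenzene-3,1-diyl)]dibutan-1-one | CCCC(=O)c1c(O)cc(O)c(Cc2c(O)cc(O)c(C(=O)CCC)c2O)c1O | intermediate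
7 | 2-butanoyl-3-hydroxy-4,4-dimethyl-6-methylidenecyclohex-2-ene-1,5-dione (not isolated) | CCCC(=O)C1=C(O)C(C)(C)C(=O)C(=C)C1=O | intermediate
8 | three-ring chain A–B–C: 2-butanoyl-6-{[3-butanoyl-5-(3-butanoyl-2,4,6-trihydroxybenzyl)-2,4,6-trihydroxyphenyl]methyl}-3,5-dihydroxy-4,4-dimethylcyclohexa-2,5-dien-1-one | CCCC(=O)C1=C(O)C(C)(C)C(O)=C(Cc2c(O)c(Cc3c(O)cc(O)c(C(=O)CCC)c3O)c(O)c(C(=O)CCC)c2O)C1=O | intermediate
9 | Mannich base of 8, carrying CH2N(CH3)2 on the open carbon of ring C (not isolated) | CCCC(=O)C1=C(O)C(C)(C)C(O)=C(Cc2c(O)c(Cc3c(O)c(CN(C)C)c(O)c(C(=O)CCC)c3O)c(O)c(C(=O)CCC)c2O)C1=O | intermediate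
10 | ortho-quinone methide of 8, ring C as a 6-methylidenecyclohexa-2,4-dienone (not isolated) | CCCC(=O)C1=C(O)C(C)(C)C(O)=C(Cc2c(O)c(CC3=C(O)C(=C)C(=O)C(C(=O)CCC)=C3O)c(O)c(C(=O)CCC)c2O)C1=O | intermediate
11 | CNP0237140.0, six-ring chain A–B–C–CH2–C′–B′–A′ | CCCC(=O)C1=C(O)C(C)(C)C(O)=C(Cc2c(O)c(Cc3c(O)c(Cc4c(O)c(Cc5c(O)c(CC6=C(O)C(C)(C)C(O)=C(C(=O)CCC)C6=O)c(O)c(C(=O)CCC)c5O)c(O)c(C(=O)CCC)c4O)c(O)c(C(=O)CCC)c3O)c(O)c(C(=O)CCC)c2O)C1=O | target

## Step count and risks

Total step count: 6. Longest linear sequence: 5 steps (steps 1, 2, 3, 5 and 6); step 4 is the side branch that supplies 6.

**Step 6 (key step).** The most likely failure is exchange of bridges during the heating that 9 needs to lose HNMe2. A bridge next to ring A can fragment by retro-Michael cleavage and recombine, which would spread the material over chains of other lengths. Slow coupling through aggregation of the polyphenolic chains is the second concern.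

The fallback sets out from 6 (with 5) and returns at 11. It changes the order of bond formation so that the two most labile bridges are made last and under the mildest conditions:
- 6, in excess, would be condensed with formaldehyde (37% aq. CH2O, 1% aq. KOH, 0 °C; then HCl) to the four-ring chain 1,1'-{methylenebis[(5-butanoyl-2,4,6-trihydroxybenzene-3,1-diyl)methylene(2,4,6-trihydroxybenzene-3,1-diyl)]}dibutan-1-one F1, which is open at both end rings.
- F1 would be capped at both open carbons with two equivalents of 5 (AcOH, 1,4-dioxane, 40 °C) to give 11.

The electrophile 7 forms without loss of aromaticity, so no step after the capping would heat a filicinic bridge. The price is that the length of F1 rests on stoichiometry and separation and is no longer fixed by the structure.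

**Step 5.** The likely failure is loss of control over the extent of capping: alkylation of both open carbons of 6, and retro-Mannich release of free 4 followed by self-coupling of the filicinic unit.

The fallback sets out from 5 (with 3) and returns at 8. It adds one ring at a time:
- 5 would be added to a five-fold excess of the cheap monomer 3 (AcOH, 1,4-dioxane, 40 °C) to give the two-ring unit 2-butanoyl-6-(3-butanoyl-2,4,6-trihydroxybenzyl)-3,5-dihydroxy-4,4-dimethylcyclohexa-2,5-dien-1-one F2.
- F2 would be aminomethylated at its single open carbon (Me2NCH2NMe2, CH2Cl2, 0 °C) to the Mannich base F3.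
- F3 would be heated with excess 3 (AcOH, 1,4-dioxane, 70 °C) to give 8.

The by-products of over-alkylation then differ from the product by a whole ring or more, and neither 6 nor step 4 is needed.

**Step 2.** The likely failure is poor control of the degree and site of methylation: reaction at the second open ring carbon, incomplete second methylation and some O-methylation.

The fallback sets out from 2 and returns at 4. It blocks the second open carbon before methylation:
- Purchased methyl 2,4,6-trihydroxybenzoate F4 would be acylated with 2 (AlCl3, CH2Cl2/MeNO2) to methyl 3-butanoyl-2,4,6-trihydroxybenzoate F5, which has one open ring carbon.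
- F5 would be methylated twice at that carbon (NaOMe, MeI, MeOH) to methyl 5-butanoyl-2,4-dihydroxy-3,3-dimethyl-6-oxocyclohexa-1,4-diene-1-carboxylate F6.
- F6 would be saponified and decarboxylated (aq. NaOH, 60 °C; then HCl, warm) to give 4.

## Further compounds

F1 | step 6 | four-ring chain of 3 joined by three CH2 groups, open at both end rings | CCCC(=O)c1c(O)cc(O)c(Cc2c(O)c(Cc3c(O)c(Cc4c(O)cc(O)c(C(=O)CCC)c4O)c(O)c(C(=O)CCC)c3O)c(O)c(C(=O)CCC)c2O)c1O
F2 | step 5 | 2-butanoyl-6-(3-butanoyl-2,4,6-trihydroxybenzyl)-3,5-dihydroxy-4,4-dimethylcyclohexa-2,5-dien-1-one | CCCC(=O)C1=C(O)C(C)(C)C(O)=C(Cc2c(O)cc(O)c(C(=O)CCC)c2O)C1=O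
F3 | step 5 | Mannich base of F2, carrying CH2N(CH3)2 on the open carbon of the aromatic ring | CCCC(=O)C1=C(O)C(C)(C)C(O)=C(Cc2c(O)c(CN(C)C)c(O)c(C(=O)CCC)c2O)C1=O
F4 | step 2 | methyl 2,4,6-trihydroxybenzoate (purchased) | COC(=O)c1c(O)cc(O)cc1O
F5 | step 2 | methyl 3-butanoyl-2,4,6-trihydroxybenzoate | CCCC(=O)c1c(O)cc(O)c(C(=O)OC)c1O
F6 | step 2 | methyl 5-butanoyl-2,4-dihydroxy-3,3-dimethyl-6-oxocyclohexa-1,4-diene-1-carboxylate | CCCC(=O)C1=C(O)C(C)(C)C(O)=C(C(=O)OC)C1=O
A1 | alternative 1 | two-ring compound A–CH2–A′ (methylenebis(butyrylfilicinic acid)) | CCCC(=O)C1=C(O)C(C)(C)C(O)=C(CC2=C(O)C(C)(C)C(O)=C(C(=O)CCC)C2=O)C1=O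
A2 | alternative 1 | three-ring compound A–CH2–B–CH2–A′ | CCCC(=O)C1=C(O)C(C)(C)C(O)=C(Cc2c(O)c(CC3=C(O)C(C)(C)C(O)=C(C(=O)CCC)C3=O)c(O)c(C(=O)CCC)c2O)C1=O
A3 | alternative 2 | five-ring chain A–B–C–C′–B′ with one open carbon on the last ring | CCCC(=O)C1=C(O)C(C)(C)C(O)=C(Cc2c(O)c(Cc3c(O)c(Cc4c(O)c(Cc5c(O)cc(O)c(C(=O)CCC)c5O)c(O)c(C(=O)CCC)c4O)c(O)c(C(=O)CCC)c3O)c(O)c(C(=O)CCC)c2O)C1=O
A4 | alternative 3 | acyl-free six-ring skeleton (two filicinic acid end rings, four phloroglucinol rings, five CH2 bridges) | CC1(C)C(O)=CC(=O)C(Cc2c(O)c(Cc3c(O)c(Cc4c(O)c(Cc5c(O)c(CC6=C(O)C(C)(C)C(O)=CC6=O)c(O)cc5O)c(O)cc4O)c(O)cc3O)c(O)cc2O)=C1O
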